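The target is cut at the C3–aryl bond between its two trans-dihydrobenzofurans and at the Z-stilbene. The dihydrobenzofuran that carries the stilbene has (S)-C2 bearing O1 and the 4-hydroxyphenyl ring, C6–OH on ring A and the styryl carbon at C4. This is the chromanone of (S)-naringenin with ring A moved from C4 to C3. One oxidative 1,2-aryl shift on a 5-O-benzyl, 7-O-methyl, 4′-O-pivaloyl flavanone therefore forms C3–C3a, shrinks the pyranone to the five-membered ring and turns the former carbonyl carbon into a trans ester on C3. That ester is later exchanged, by decarboxylative arylation, for the separately made (2R,3R)-dihydrobenzofuran.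

Key step: step 4

Assumption: Rh2(R-PTAD)4 is taken to deliver the (2S,3R)-cis insertion product 15; if the substrate responds with the opposite sense, Rh2(S-PTAD)4 is used instead and nothing else changes.
Locants: unprimed numbers refer to the dihydrobenzofuran that carries the stilbene (ring A is its benzo ring), primed numbers to the second dihydrobenzofuran (ring B is its benzo ring).

**Naringenin line**

Step 1
Reactants: 1 (S)-naringenin
Product: 2 (S)-7-O-methylnaringenin
Conditions: MeOH (1.05 equiv), PPh3, DIAD, THF, 0 °C → rt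
Reagents that add atoms: methanol, CO
Why: Mitsunobu etherification alkylates the most acidic phenol (7-OH, para to the carbonyl) without free base, so C2 is not exposed to conditions that open the flavanone to the chalcone.

Step 2
Reactants: 2 (S)-7-O-methylnaringenin
Product: 3 (S)-7-O-methyl-4′-O-pivaloylnaringenin
Conditions: PivCl (1.1 equiv), pyridine, CH2Cl2, 0 °C
Reagents that add atoms: pivaloyl chloride, CC(C)(C)C(=O)Cl
Why: Acylation with the hindered acid chloride should take the free 4′-OH and leave the 5-OH, which is hydrogen-bonded to the carbonyl, untouched (phenol O-acylation).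

Step 3
Reactants: 3 (S)-7-O-methyl-4′-O-pivaloylnaringenin
Product: 4 (S)-5-O-benzyl-7-O-methyl-4′-O-pivaloylnaringenin
Conditions: BnOH (1.5 equiv), PPh3, DIAD, THF, 0 → 40 °C
Reagents that add atoms: benzyl alcohol, OCc1ccccc1
Why: A second Mitsunobu etherification should alkylate the only remaining phenol, the chelated 5-OH, which is slower but still acidic enough with excess reagents, again without base at the C2 stereocentre.

Step 4
Reactants: 4 (S)-5-O-benzyl-7-O-methyl-4′-O-pivaloylnaringenin
Product: 5 methyl (2S,3S)-4-benzyloxy-6-methoxy-2-(4-pivaloyloxyphenyl)-2,3-dihydrobenzofuran-3-carboxylate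
Conditions: PhI(OAc)2 (1.2 equiv), conc. H2SO4 (cat.), HC(OMe)3, 0 °C → rt; aq. NaHCO3
Reagents that add atoms: trimethyl orthoformate, COC(OC)OC; water (work-up), O
Why: Acidic trimethyl orthoformate converts the C4 ketone into its dimethyl ketal and methyl enol ether, PhI(OAc)2 delivers trivalent iodine to C3 on the face anti to the C2 aryl group, and the ring A carbon C4a then shifts from C4 to C3 as iodobenzene leaves; the dimethoxycarbenium ion is trapped as the orthoester, which gives the methyl ester on aqueous work-up. The closest known reaction type is the oxidative ring contraction of flavanones to trans methyl 2-aryl-2,3-dihydrobenzofuran-3-carboxylates with trivalent iodine or Tl(NO3)3 in trimethyl orthoformate. The dihydrofuran ring is closed not by a cyclisation but by this 1,2-aryl shift through an aryl-bridged transition state, which forms C3–C3a as C4–C4a breaks. The new C3 centre is controlled by C2: iodine adds anti to the C2 aryl group and migration inverts C3, which places the ester trans to the aryl group, and this is also the thermodynamic isomer at an epimerisable centre. The step needs ring A migration to win over migration of the C2 aryl group (isoflavone) and over elimination (flavone); the 7-OMe para and the 5-OBn ortho to C4a make ring A the best migrating group, and the 4′-pivalate makes the C2 aryl group a poor one.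

Step 5
Reactants: 5 methyl (2S,3S)-4-benzyloxy-6-methoxy-2-(4-pivaloyloxyphenyl)-2,3-dihydrobenzofuran-3-carboxylate
Product: 6 (2S,3S)-4-benzyloxy-6-methoxy-2-(4-pivaloyloxyphenyl)-2,3-dihydrobenzofuran-3-carboxylic acid
Conditions: LiI (excess), EtOAc, reflux; aq. HCl
Reagents that add atoms: none
Why: Iodide attacks the ester methyl group and not an acyl carbon (SN2 O-demethylation of a methyl ester), so the aryl pivalate and the benzyl ether should survive and the trans arrangement is kept.

**Second dihydrobenzofuran**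

Step 6
Reactants: 7 5-bromo-2-hydroxy-3-methoxybenzaldehyde; 8 4-methoxybenzyl chloride
Product: 9 5-bromo-3-methoxy-2-(4-methoxybenzyloxy)benzaldehyde
Conditions: K2CO3, DMF, 60 °C
Reagents that add atoms: none
Why: The phenoxide displaces chloride from the benzylic halide (Williamson ether synthesis), installing the CH2 that later becomes C2′.

Step 7
Reactants: 9 5-bromo-3-methoxy-2-(4-methoxybenzyloxy)benzaldehyde; 10 (3,5-dimethoxyphenyl)magnesium chloride
Product: 11 rac-[5-bromo-3-methoxy-2-(4-methoxybenzyloxy)phenyl](3,5-dimethoxyphenyl)methanol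
Conditions: THF, 0 °C; aq. NH4Cl
Reagents that add atoms: none
Why: Grignard addition to the aldehyde is fast at 0 °C, where the aryl bromide does not exchange with an arylmagnesium halide; the racemic carbinol centre is removed in the next step.

Step 8
Reactants: 11 rac-[5-bromo-3-methoxy-2-(4-methoxybenzyloxy)phenyl](3,5-dimethoxyphenyl)methanol
Product: 12 [5-bromo-3-methoxy-2-(4-methoxybenzyloxy)phenyl](3,5-dimethoxyphenyl)methanone
Conditions: MnO2 (activated), CH2Cl2, rt
Reagents that add atoms: none
Why: Activated MnO2 oxidises the doubly benzylic carbinol to the diaryl ketone without touching the ethers or the bromide (benzylic alcohol oxidation).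

Step 9
Reactants: 12 [5-bromo-3-methoxy-2-(4-methoxybenzyloxy)phenyl](3,5-dimethoxyphenyl)methanone
Product: 13 hydrazone of ketone 12 (E/Z mixture)
Conditions: N2H4·H2O (excess), AcOH (cat.), EtOH, 80 °C
Reagents that add atoms: hydrazine, NN
Why: Acid-catalysed condensation of the diaryl ketone with excess hydrazine gives the free hydrazone, whose C=N geometry is irrelevant because it is lost in the diazo compound.

Step 10
Reactants: 13 hydrazone of ketone 12
Product: 15 (2S,3R)-5-bromo-3-(3,5-dimethoxyphenyl)-7-methoxy-2-(4-methoxyphenyl)-2,3-dihydrobenzofuran, via diaryldiazomethane 14 (not isolated)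
Conditions: MnO2, CH2Cl2, 0 °C; filter; Rh2(R-PTAD)4 (1 mol%), CH2Cl2, 0 °C → rt
Reagents that add atoms: none
Why: MnO2 dehydrogenates the hydrazone to the diaryldiazomethane, and the chiral dirhodium tetracarboxylate turns it into a donor/donor carbene that inserts into the neighbouring benzylic ether C–H bond (1,5-insertion), the catalyst setting both C2′ and C3′ in the cis product (enantioselective intramolecular carbene C–H insertion).

Step 11
Reactants: 15 (2S,3R)-5-bromo-3-(3,5-dimethoxyphenyl)-7-methoxy-2-(4-methoxyphenyl)-2,3-dihydrobenzofuran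
Product: 16 (2R,3R)-5-bromo-3-(3,5-dimethoxyphenyl)-7-methoxy-2-(4-methoxyphenyl)-2,3-dihydrobenzofuran
Conditions: CF3CO2H, CH2Cl2 (dilute), 0 °C → rt
Reagents that add atoms: none
Why: Acid ionises the C2′–O bond to a 4-methoxybenzylic cation that re-closes on the phenol oxygen, which should equilibrate C2′ to the more stable trans isomer while C3′ keeps its configuration (acid-mediated epimerisation of a 2-aryl-2,3-dihydrobenzofuran).

**Alkyne**

Step 12
Reactants: 17 4-ethynylphenol
Product: 18 4-ethynylphenyl pivalate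
Conditions: PivCl, Et3N, CH2Cl2, 0 °C
Reagents that add atoms: pivaloyl chloride, CC(C)(C)C(=O)Cl
Why: Simple phenol acylation gives a stable alkyne whose protecting group matches the esters used in the end game.

**Union and end game**

Step 13
Reactants: 6 (2S,3S)-4-benzyloxy-6-methoxy-2-(4-pivaloyloxyphenyl)-2,3-dihydrobenzofuran-3-carboxylic acid; 16 (2R,3R)-5-bromo-3-(3,5-dimethoxyphenyl)-7-methoxy-2-(4-methoxyphenyl)-2,3-dihydrobenzofuran
Product: 21 (2S,3S)-4-benzyloxy-3-[(2R,3R)-3-(3,5-dimethoxyphenyl)-7-methoxy-2-(4-methoxyphenyl)-2,3-dihydrobenzofuran-5-yl]-6-methoxy-2-(4-pivaloyloxyphenyl)-2,3-dihydrobenzofuran, via N-acyloxyphthalimide ester 19 (not isolated), via arylzinc chloride 20 (not isolated)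
Conditions: 6, N-hydroxyphthalimide, DIC, DMAP (cat.), CH2Cl2, rt, concentrate; 16 (2 equiv), t-BuLi (2 equiv per bromide), THF, −78 °C, then ZnCl2, → rt; combine, NiCl2·glyme (20 mol%), 4,4′-di-tert-butyl-2,2′-bipyridine (40 mol%), THF/DMF, rt
Reagents that add atoms: none
Why: Low-valent nickel reduces ester 19, which fragments to CO2, phthalimide anion and the C3 benzylic radical, and this radical combines with the aryl–nickel species formed from 20 and undergoes reductive elimination on the face away from the C2 aryl group, so the new (3S) centre should be set trans by substrate control (nickel-catalysed decarboxylative Negishi-type arylation of a redox-active ester).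

Step 14
Reactants: 21 benzyl ether from step 13
Product: 22 (2S,3S)-3-[(2R,3R)-3-(3,5-dimethoxyphenyl)-7-methoxy-2-(4-methoxyphenyl)-2,3-dihydrobenzofuran-5-yl]-4-hydroxy-6-methoxy-2-(4-pivaloyloxyphenyl)-2,3-dihydrobenzofuran
Conditions: H2 (1 atm), Pd/C, EtOAc, rt
Reagents that add atoms: none
Why: Hydrogenolysis of the aryl benzyl ether is much faster than cleavage of the cyclic benzylic C–O bonds, and no halide, alkene or alkyne is present (O-debenzylation).

Step 15
Reactants: 22 C4 phenol from step 14
Product: 23 C4 trifluoromethanesulfonate of phenol 22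
Conditions: Tf2O, pyridine, CH2Cl2, 0 °C
Reagents that add atoms: trifluoromethanesulfonic anhydride, O=S(=O)(OS(=O)(=O)C(F)(F)F)C(F)(F)F
Why: The only free hydroxyl is sulfonylated by the small, highly reactive anhydride in spite of its hindered position (phenol triflation).

Step 16
Reactants: 23 C4 triflate from step 15
Product: 25 hexapivalate triflate (all five former methyl ethers and the 4-hydroxyphenyl group at C2 as pivalates), via pentaphenol triflate 24 (not isolated)
Conditions: BBr3 (excess), CH2Cl2, −78 °C → rt; MeOH, evaporate; PivCl, pyridine, DMAP (cat.), CH2Cl2, rt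
Reagents that add atoms: pivaloyl chloride, CC(C)(C)C(=O)Cl
Why: BBr3 cleaves the five aryl methyl ethers while the aryl triflate is inert and before any alkyne or stilbene is present for acid to cyclise onto ring B, any reversible opening of a benzylic C–O bond should re-close to the trans ring, and pivaloylation of crude 24 restores the original pivalate if it was lost and gives one base-labile protecting group (Lewis acid ether cleavage, then acylation).

Step 17
Reactants: 25 hexapivalate triflate; 18 4-ethynylphenyl pivalate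
Product: 26 heptapivalate diarylalkyne, the C4 triflate replaced by a (4-pivaloyloxyphenyl)ethynyl group
Conditions: PdCl2(PPh3)2 (5 mol%), CuI (10 mol%), Et3N, DMF, 70 °C
Reagents that add atoms: none
Why: Zerovalent palladium inserts into the C–O bond of the electron-poor aryl triflate and the copper acetylide of 18 transmetalates, while aryl pivalates are inert to palladium under these conditions (Sonogashira coupling).

Step 18
Reactants: 26 heptapivalate diarylalkyne
Product: 27 heptapivalate of the target (Z-stilbene)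
Conditions: H2 (1 atm), Pd/CaCO3 poisoned with Pb(OAc)2 (Lindlar catalyst), quinoline, EtOAc, rt
Reagents that add atoms: none
Why: Hydrogen is delivered syn to the alkyne on the poisoned palladium surface and quinoline suppresses over-reduction, so the Z-alkene should form with esters and benzylic ethers untouched (Lindlar semi-hydrogenation).

Step 19
Reactants: 27 heptapivalate of the target
Product: 28 CNP0172909.2
Conditions: K2CO3, MeOH/THF (degassed), rt → 40 °C, dark; AcOH
Reagents that add atoms: none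
Why: Methoxide transesterifies the seven aryl pivalates under non-acidic conditions that neither isomerise the Z-alkene nor ionise the benzylic ethers, and any base-induced opening of a 2-(4-hydroxyphenyl) ring through its quinone methide is reversible toward the trans rings already present (ester methanolysis).

**Compound list**

1 | (S)-naringenin | O=C1C[C@@H](c2ccc(O)cc2)Oc2cc(O)cc(O)c12 | starting material
2 | (S)-7-O-methylnaringenin | O=C1C[C@@H](c2ccc(O)cc2)Oc2cc(OC)cc(O)c12 | intermediate
3 | (S)-7-O-methyl-4′-O-pivaloylnaringenin | O=C1C[C@@H](c2ccc(OC(=O)C(C)(C)C)cc2)Oc2cc(OC)cc(O)c12 | intermediate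
4 | (S)-5-O-benzyl-7-O-methyl-4′-O-pivaloylnaringenin | O=C1C[C@@H](c2ccc(OC(=O)C(C)(C)C)cc2)Oc2cc(OC)cc(OCc3ccccc3)c12 | intermediate
5 | methyl (2S,3S)-4-benzyloxy-6-methoxy-2-(4-pivaloyloxyphenyl)-2,3-dihydrobenzofuran-3-carboxylate | c1ccccc1COc1cc(OC)cc2c1[C@H](C(=O)OC)[C@@H](c1ccc(OC(=O)C(C)(C)C)cc1)O2 | intermediate
6 | (2S,3S)-4-benzyloxy-6-methoxy-2-(4-pivaloyloxyphenyl)-2,3-dihydrobenzofuran-3-carboxylic acid | c1ccccc1COc1cc(OC)cc2c1[C@H](C(=O)O)[C@@H](c1ccc(OC(=O)C(C)(C)C)cc1)O2 | intermediate
7 | 5-bromo-2-hydroxy-3-methoxybenzaldehyde | O=Cc1cc(Br)cc(OC)c1O | starting material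
8 | 4-methoxybenzyl chloride | ClCc1ccc(OC)cc1 | starting material
9 | 5-bromo-3-methoxy-2-(4-methoxybenzyloxy)benzaldehyde | O=Cc1cc(Br)cc(OC)c1OCc1ccc(OC)cc1 | intermediate
10 | (3,5-dimethoxyphenyl)magnesium chloride (THF solution) | COc1cc(OC)cc([Mg]Cl)c1 | starting material
11 | rac-[5-bromo-3-methoxy-2-(4-methoxybenzyloxy)phenyl](3,5-dimethoxyphenyl)methanol | OC(c1cc(OC)cc(OC)c1)c1cc(Br)cc(OC)c1OCc1ccc(OC)cc1 | intermediate
12 | [5-bromo-3-methoxy-2-(4-methoxybenzyloxy)phenyl](3,5-dimethoxyphenyl)methanone | O=C(c1cc(OC)cc(OC)c1)c1cc(Br)cc(OC)c1OCc1ccc(OC)cc1 | intermediate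
13 | hydrazone of ketone 12 (E/Z mixture) | NN=C(c1cc(OC)cc(OC)c1)c1cc(Br)cc(OC)c1OCc1ccc(OC)cc1 | intermediate
14 | [5-bromo-3-methoxy-2-(4-methoxybenzyloxy)phenyl](3,5-dimethoxyphenyl)diazomethane | [N-]=[N+]=C(c1cc(OC)cc(OC)c1)c1cc(Br)cc(OC)c1OCc1ccc(OC)cc1 | intermediate
15 | (2S,3R)-5-bromo-3-(3,5-dimethoxyphenyl)-7-methoxy-2-(4-methoxyphenyl)-2,3-dihydrobenzofuran (cis) | Brc1cc(OC)c2c(c1)[C@@H](c1cc(OC)cc(OC)c1)[C@@H](c1ccc(OC)cc1)O2 | intermediate
16 | (2R,3R)-5-bromo-3-(3,5-dimethoxyphenyl)-7-methoxy-2-(4-methoxyphenyl)-2,3-dihydrobenzofuran (trans) | Brc1cc(OC)c2c(c1)[C@@H](c1cc(OC)cc(OC)c1)[C@H](c1ccc(OC)cc1)O2 | intermediate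
17 | 4-ethynylphenol | C#Cc1ccc(O)cc1 | starting material
18 | 4-ethynylphenyl pivalate | C#Cc1ccc(OC(=O)C(C)(C)C)cc1 | intermediate
19 | 1,3-dioxoisoindolin-2-yl (2S,3S)-4-benzyloxy-6-methoxy-2-(4-pivaloyloxyphenyl)-2,3-dihydrobenzofuran-3-carboxylate | c1ccccc1COc1cc(OC)cc2c1[C@H](C(=O)ON3C(=O)c4ccccc4C3=O)[C@@H](c1ccc(OC(=O)C(C)(C)C)cc1)O2 | intermediate
20 | [(2R,3R)-3-(3,5-dimethoxyphenyl)-7-methoxy-2-(4-methoxyphenyl)-2,3-dihydrobenzofuran-5-yl]zinc chloride | Cl[Zn]c1cc(OC)c2c(c1)[C@@H](c1cc(OC)cc(OC)c1)[C@H](c1ccc(OC)cc1)O2 | intermediate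
21 | (2S,3S)-4-benzyloxy-3-[(2R,3R)-3-(3,5-dimethoxyphenyl)-7-methoxy-2-(4-methoxyphenyl)-2,3-dihydrobenzofuran-5-yl]-6-methoxy-2-(4-pivaloyloxyphenyl)-2,3-dihydrobenzofuran | c1ccccc1COc1cc(OC)cc2c1[C@H](c1cc(OC)c3c(c1)[C@@H](c1cc(OC)cc(OC)c1)[C@H](c1ccc(OC)cc1)O3)[C@@H](c1ccc(OC(=O)C(C)(C)C)cc1)O2 | intermediate
22 | C4 phenol: as 21 with 4-hydroxy in place of 4-benzyloxy | Oc1cc(OC)cc2c1[C@H](c1cc(OC)c3c(c1)[C@@H](c1cc(OC)cc(OC)c1)[C@H](c1ccc(OC)cc1)O3)[C@@H](c1ccc(OC(=O)C(C)(C)C)cc1)O2 | intermediate
23 | C4 trifluoromethanesulfonate of 22 | FC(F)(F)S(=O)(=O)Oc1cc(OC)cc2c1[C@H](c1cc(OC)c3c(c1)[C@@H](c1cc(OC)cc(OC)c1)[C@H](c1ccc(OC)cc1)O3)[C@@H](c1ccc(OC(=O)C(C)(C)C)cc1)O2 | intermediate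
24 | pentaphenol triflate: 23 with all five methoxy groups as hydroxy groups | FC(F)(F)S(=O)(=O)Oc1cc(O)cc2c1[C@H](c1cc(O)c3c(c1)[C@@H](c1cc(O)cc(O)c1)[C@H](c1ccc(O)cc1)O3)[C@@H](c1ccc(OC(=O)C(C)(C)C)cc1)O2 | intermediate
25 | hexapivalate triflate: (2S,3S)-3-[(2R,3R)-3-[3,5-bis(pivaloyloxy)phenyl]-7-pivaloyloxy-2-(4-pivaloyloxyphenyl)-2,3-dihydrobenzofuran-5-yl]-6-pivaloyloxy-2-(4-pivaloyloxyphenyl)-2,3-dihydrobenzofuran-4-yl trifluoromethanesulfonate | FC(F)(F)S(=O)(=O)Oc1cc(OC(=O)C(C)(C)C)cc2c1[C@H](c1cc(OC(=O)C(C)(C)C)c3c(c1)[C@@H](c1cc(OC(=O)C(C)(C)C)cc(OC(=O)C(C)(C)C)c1)[C@H](c1ccc(OC(=O)C(C)(C)C)cc1)O3)[C@@H](c1ccc(OC(=O)C(C)(C)C)cc1)O2 | intermediate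
26 | heptapivalate diarylalkyne: 25 with the triflate replaced by a (4-pivaloyloxyphenyl)ethynyl group | CC(C)(C)C(=O)Oc1ccc(C#Cc2cc(OC(=O)C(C)(C)C)cc3c2[C@H](c2cc(OC(=O)C(C)(C)C)c4c(c2)[C@@H](c2cc(OC(=O)C(C)(C)C)cc(OC(=O)C(C)(C)C)c2)[C@H](c2ccc(OC(=O)C(C)(C)C)cc2)O4)[C@@H](c2ccc(OC(=O)C(C)(C)C)cc2)O3)cc1 | intermediate
27 | heptapivalate of the target (Z-stilbene) | CC(C)(C)C(=O)Oc1ccc(/C=C\c2cc(OC(=O)C(C)(C)C)cc3c2[C@H](c2cc(OC(=O)C(C)(C)C)c4c(c2)[C@@H](c2cc(OC(=O)C(C)(C)C)cc(OC(=O)C(C)(C)C)c2)[C@H](c2ccc(OC(=O)C(C)(C)C)cc2)O4)[C@@H](c2ccc(OC(=O)C(C)(C)C)cc2)O3)cc1 | intermediate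
28 | CNP0172909.2: (2S,3S)-3-[(2R,3R)-3-(3,5-dihydroxyphenyl)-7-hydroxy-2-(4-hydroxyphenyl)-2,3-dihydrobenzofuran-5-yl]-2-(4-hydroxyphenyl)-4-[(Z)-2-(4-hydroxyphenyl)ethenyl]-2,3-dihydrobenzofuran-6-ol | Oc1ccc(/C=C\c2cc(O)cc3c2[C@H](c2cc(O)c4c(c2)[C@@H](c2cc(O)cc(O)c2)[C@H](c2ccc(O)cc2)O4)[C@@H](c2ccc(O)cc2)O3)cc1 | target

**Step count and risks**

Total step count: 19. Longest linear sequence: 13 steps (steps 6–11 and 13–19, from 7); the naringenin line is 12 steps (steps 1–5 and 13–19).

Steps most likely to fail: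

1. Step 4 (key step). The iodinated ketal may eliminate to the flavone, the electron-rich ring A may be iodinated or over-oxidised, or the C2 aryl group may migrate in place of ring A. Fallback: set out from 4 and make the same C3–C3a bond by a Wolff ring contraction. Deprotonation with LiN(SiMe3)2 in THF at −78 °C, trifluoroacetylation with CF3CO2CH2CF3 and diazo transfer with MsN3/Et3N in MeCN should give (R)-5-benzyloxy-3-diazo-7-methoxy-2-(4-pivaloyloxyphenyl)chroman-4-one F1 (the descriptor changes by priority only; the C2 geometry is that of 4). Irradiation in methanol (or PhCO2Ag/Et3N) then shifts ring A from C4 to the diazo carbon, methanol is captured, and equilibration of C3 with DBU brings the route back at 5.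

2. Step 13. The hindered C3 radical may be captured too slowly, so that reduction, dimerisation or oxidation to the benzofuran compete; the valuable arylzinc may be lost to homocoupling; facial control may be weaker than expected. Fallback: set out from 6 and 16 and come back at 21 with no new compound (F0), by metallaphotoredox decarboxylative arylation with Ir[dF(CF3)ppy]2(dtbbpy)PF6 (1 mol%), NiCl2·glyme (10 mol%), 4,4′-di-tert-butyl-2,2′-bipyridine, Cs2CO3, DMF and blue light. The photocatalyst oxidises the carboxylate of 6, loss of CO2 gives the same C3 radical, and the aryl–nickel bromide formed directly from 16 by oxidative addition intercepts it; neither the activated ester nor the organozinc is needed.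

3. Step 10. The added methoxy group next to the reacting ether may erode the enantioselectivity, the sense of induction may be the opposite one, or the diazo compound may dimerise to the azine. Fallback: set out from 13 and give up catalyst control, using the naringenin-derived half as the resolving element. Oxidation with MnO2 and insertion with achiral Rh2(OAc)4 should give 15 together with its enantiomer (2R,3S)-5-bromo-3-(3,5-dimethoxyphenyl)-7-methoxy-2-(4-methoxyphenyl)-2,3-dihydrobenzofuran F2. Epimerisation with CF3CO2H gives 16 together with its enantiomer, the (2S,3S)-bromide F3. Lithiation and zincation give 20 together with its enantiomer, the (2S,3S)-arylzinc chloride F4. Coupling with 19 as in step 13 then gives 21 and its (2′S,3′S)-diastereomer F5, which are diastereomers and should separate by ordinary chromatography; the route comes back at 21.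

**Further compounds**

F1 | step 4 | (R)-5-benzyloxy-3-diazo-7-methoxy-2-(4-pivaloyloxyphenyl)chroman-4-one | O=C1C(=[N+]=[N-])[C@@H](c2ccc(OC(=O)C(C)(C)C)cc2)Oc2cc(OC)cc(OCc3ccccc3)c12
F0 | step 13 | none | none
F2 | step 10 | (2R,3S)-5-bromo-3-(3,5-dimethoxyphenyl)-7-methoxy-2-(4-methoxyphenyl)-2,3-dihydrobenzofuran | Brc1cc(OC)c2c(c1)[C@H](c1cc(OC)cc(OC)c1)[C@H](c1ccc(OC)cc1)O2
F3 | step 10 | (2S,3S)-5-bromo-3-(3,5-dimethoxyphenyl)-7-methoxy-2-(4-methoxyphenyl)-2,3-dihydrobenzofuran | Brc1cc(OC)c2c(c1)[C@H](c1cc(OC)cc(OC)c1)[C@@H](c1ccc(OC)cc1)O2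
F4 | step 10 | [(2S,3S)-3-(3,5-dimethoxyphenyl)-7-methoxy-2-(4-methoxyphenyl)-2,3-dihydrobenzofuran-5-yl]zinc chloride | Cl[Zn]c1cc(OC)c2c(c1)[C@H](c1cc(OC)cc(OC)c1)[C@@H](c1ccc(OC)cc1)O2
F5 | step 10 | (2S,3S)-4-benzyloxy-3-[(2S,3S)-3-(3,5-dimethoxyphenyl)-7-methoxy-2-(4-methoxyphenyl)-2,3-dihydrobenzofuran-5-yl]-6-methoxy-2-(4-pivaloyloxyphenyl)-2,3-dihydrobenzofuran | c1ccccc1COc1cc(OC)cc2c1[C@H](c1cc(OC)c3c(c1)[C@H](c1cc(OC)cc(OC)c1)[C@@H](c1ccc(OC)cc1)O3)[C@@H](c1ccc(OC(=O)C(C)(C)C)cc1)O2
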